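**Strategy.** The route rests on closing ring C through its aryl ether bond, O1–C8a. In ring A, C8a lies meta to both phenolic oxygens (on C5 and C7), para to the prenylated C6 and ortho to the C4 carbonyl, so it can be marked with fluorine from 5-fluororesorcinol and activated for substitution by the ketone. One operation formylates a 2-fluoroaryl methyl ketone and lets the resulting enolate oxygen displace fluoride, giving the 6-prenylchromone with no 8-prenyl isomer possible. The precursor is a fully substituted 2-fluoroacetophenone made by two directed lithiations. A rhodium-catalysed asymmetric 1,4-addition of the geranylated ring B boronic acid then sets C2, and acid removes the MOM groups.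

Key step: step 4

Remark: 5-fluorobenzene-1,3-diol is taken as a purchasable starting material (otherwise it is one BBr3 demethylation away from 1-fluoro-3,5-dimethoxybenzene), and the single stereocenter of the target, C2, is (S).

**Step 1**
Reactants: 1 5-fluorobenzene-1,3-diol
Product: 2 1-fluoro-3,5-bis(methoxymethoxy)benzene
Conditions: MOMCl, i-Pr2NEt, CH2Cl2, 0 °C to rt
Reagents that add atoms: chloromethyl methyl ether (MOMCl), COCCl
Why: O-alkylation of both phenols by the reactive α-chloro ether under amine base (Williamson-type etherification) should give the bis-acetal, whose oxygens later direct the two lithiations.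

**Step 2**
Reactants: 2 1-fluoro-3,5-bis(methoxymethoxy)benzene; 3 prenyl bromide
Product: 5 5-fluoro-1,3-bis(methoxymethoxy)-2-(3-methylbut-2-en-1-yl)benzene, via aryllithium 4 (not isolated)
Conditions: n-BuLi, THF, −20 °C; CuBr·SMe2 (20 mol %), prenyl bromide, −78 °C to rt
Reagents that add atoms: none
Why: Directed ortho-metalation should remove the hydrogen flanked by the two OMOM groups through double chelation of n-BuLi (no polyamine additive, so coordination rather than acidity decides), this site being para to fluorine so that no aryne can form, and the copper-catalysed allylation should then occur at the primary carbon of prenyl bromide (SN2 rather than SN2').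

**Step 3**
Reactants: 5 5-fluoro-1,3-bis(methoxymethoxy)-2-(3-methylbut-2-en-1-yl)benzene
Product: 8 1-[6-fluoro-2,4-bis(methoxymethoxy)-3-(3-methylbut-2-en-1-yl)phenyl]ethan-1-one, via aryllithium 6 (not isolated), via lithium hemiaminal adduct 7 (not isolated)
Conditions: s-BuLi, THF, −78 °C; MeC(O)N(OMe)Me, −78 to −20 °C; H2O
Reagents that add atoms: N-methoxy-N-methylacetamide, CC(=O)N(C)OC
Why: A second directed ortho-metalation at one of the two symmetry-equivalent ring positions flanked by fluorine and OMOM (far more acidic than the benzylic CH2 of the prenyl group), held at −78 °C so that the ortho-fluoro aryllithium does not lose LiF, is followed by a Weinreb ketone synthesis whose chelated tetrahedral adduct prevents over-addition.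

**Step 4**
Reactants: 8 1-[6-fluoro-2,4-bis(methoxymethoxy)-3-(3-methylbut-2-en-1-yl)phenyl]ethan-1-one
Product: 10 5,7-bis(methoxymethoxy)-6-(3-methylbut-2-en-1-yl)-4H-chromen-4-one, via sodium formyl enolate 9 (not isolated)
Conditions: NaH (1.2 equiv), HCO2Et, THF, 0 °C to rt; evaporate volatiles; DMF, 90–100 °C
Reagents that add atoms: ethyl formate, CCOC=O
Why: A crossed Claisen condensation of the methyl ketone enolate with ethyl formate gives the sodium salt of the β-ketoaldehyde (a vinylogous carboxylate), whose terminal oxygen adds to C8a ipso to fluorine to give a Meisenheimer intermediate stabilised by the C4 carbonyl, and loss of fluoride (addition–elimination, SNAr) forms the O1–C8a bond. The closest known reaction type is the base-mediated, transition-metal-free intramolecular O-arylation of 1-(2-haloaryl)-1,3-dicarbonyl compounds to chromones and flavones. The γ-pyrone ring closes as a six-membered ring by attack on an aromatic sp2 carbon, formally 6-endo-trig (the C8a=C4a bond, conjugated to C4=O, takes up the charge), a mode the Baldwin rules allow. No stereocenter is formed, and the planar chromone keeps the C2=C3 bond as the acceptor for the later asymmetric arylation. The step needs O- rather than C-attack of the ambident enolate, which ring size secures (C-attack would give a four-membered ring), and a single regiochemistry, which is fixed because only C8a carries a leaving group, so that O1 ends meta to both OMOM carbons and the prenyl group at C6; intermolecular displacement of fluoride by ethoxide is suppressed by removing ethanol before heating.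

**Step 5**
Reactants: 11 4-bromophenol; 12 geranyl bromide
Product: 13 4-bromo-2-[(2E)-3,7-dimethylocta-2,6-dien-1-yl]phenol
Conditions: NaH, toluene, rt; geranyl bromide, rt to 40 °C
Reagents that add atoms: none
Why: ortho-C-Alkylation of a phenoxide: the tight sodium phenoxide ion pair in a non-polar solvent should alkylate through carbon at a free ortho position (para is blocked by bromine) at the primary carbon of geranyl bromide, which keeps the E-alkene.

**Step 6**
Reactants: 13 4-bromo-2-[(2E)-3,7-dimethylocta-2,6-dien-1-yl]phenol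
Product: 14 4-bromo-2-[(2E)-3,7-dimethylocta-2,6-dien-1-yl]-1-(methoxymethoxy)benzene
Conditions: MOMCl, i-Pr2NEt, CH2Cl2, 0 °C to rt
Reagents that add atoms: chloromethyl methyl ether (MOMCl), COCCl
Why: O-alkylation of the phenol (Williamson-type) masks the acidic OH before the organolithium and rhodium steps and gives the same protecting group as on ring A.

**Step 7**
Reactants: 14 4-bromo-2-[(2E)-3,7-dimethylocta-2,6-dien-1-yl]-1-(methoxymethoxy)benzene
Product: 17 {3-[(2E)-3,7-dimethylocta-2,6-dien-1-yl]-4-(methoxymethoxy)phenyl}boronic acid, via aryllithium 15 (not isolated), via lithium triisopropoxyborate 16 (not isolated)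
Conditions: n-BuLi, THF, −78 °C; B(Oi-Pr)3, −78 °C to rt; 1 M HCl (aq), 0 °C, brief
Reagents that add atoms: triisopropyl borate, CC(C)OB(OC(C)C)OC(C)C; water, O
Why: Bromine–lithium exchange is faster than any deprotonation at −78 °C, the aryllithium is trapped by the borate ester as an ate complex, and brief cold hydrolysis should give the boronic acid while the aryl MOM acetal survives.

**Step 8**
Reactants: 10 5,7-bis(methoxymethoxy)-6-(3-methylbut-2-en-1-yl)-4H-chromen-4-one; 17 {3-[(2E)-3,7-dimethylocta-2,6-dien-1-yl]-4-(methoxymethoxy)phenyl}boronic acid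
Product: 18 (2S)-2-{3-[(2E)-3,7-dimethylocta-2,6-dien-1-yl]-4-(methoxymethoxy)phenyl}-5,7-bis(methoxymethoxy)-6-(3-methylbut-2-en-1-yl)-2,3-dihydro-4H-chromen-4-one
Conditions: [RhCl(C2H4)2]2 (2.5 mol %), (S)-MeO-F12-BIPHEP [(S)-2,2'-bis[bis(3,4,5-trifluorophenyl)phosphino]-6,6'-dimethoxy-1,1'-biphenyl] (5.5 mol %), KOH (10 mol %), toluene/H2O 10:1, 20 °C
Reagents that add atoms: none
Why: Hayashi–Miyaura reaction, known for chromones: the aryl–rhodium species on the chiral bisphosphine inserts the C2=C3 bond and water protonates the rhodium enolate; by the accepted model for (S)-biaryl bisphosphines with cyclic enones (the face that gives (S)-3-arylcyclohexanones) the aryl group should be delivered to the chromone face that corresponds to (2S), the electron-poor ligand favouring 1,4- over 1,2-addition and the unactivated prenyl and geranyl alkenes staying untouched.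

**Step 9**
Reactants: 18 (2S)-2-{3-[(2E)-3,7-dimethylocta-2,6-dien-1-yl]-4-(methoxymethoxy)phenyl}-5,7-bis(methoxymethoxy)-6-(3-methylbut-2-en-1-yl)-2,3-dihydro-4H-chromen-4-one
Product: 19 target
Conditions: 3 M HCl (aq), MeOH, 40 °C
Reagents that add atoms: none
Why: Acid-catalysed acetal exchange with methanol should cleave the three MOM ethers under conditions mild enough to leave the ortho-prenyl and ortho-geranyl phenols uncyclised, and C2 should keep its configuration because ring opening of flavanones to chalcones requires base.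

**Compound list**

1 | 5-fluorobenzene-1,3-diol (5-fluororesorcinol) | Oc1cc(O)cc(F)c1 | starting material
2 | 1-fluoro-3,5-bis(methoxymethoxy)benzene | COCOc1cc(F)cc(OCOC)c1 | intermediate
3 | prenyl bromide (1-bromo-3-methylbut-2-ene) | CC(C)=CCBr | starting material
4 | [4-fluoro-2,6-bis(methoxymethoxy)phenyl]lithium | [Li]c1c(OCOC)cc(F)cc1OCOC | intermediate
5 | 5-fluoro-1,3-bis(methoxymethoxy)-2-(3-methylbut-2-en-1-yl)benzene | COCOc1cc(F)cc(OCOC)c1CC=C(C)C | intermediate
6 | [6-fluoro-2,4-bis(methoxymethoxy)-3-(3-methylbut-2-en-1-yl)phenyl]lithium | [Li]c1c(F)cc(OCOC)c(CC=C(C)C)c1OCOC | intermediate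
7 | lithium 1-[6-fluoro-2,4-bis(methoxymethoxy)-3-(3-methylbut-2-en-1-yl)phenyl]-1-[methoxy(methyl)amino]ethan-1-olate (racemic tetrahedral adduct) | [Li+].CC([O-])(N(C)OC)c1c(F)cc(OCOC)c(CC=C(C)C)c1OCOC | intermediate
8 | 1-[6-fluoro-2,4-bis(methoxymethoxy)-3-(3-methylbut-2-en-1-yl)phenyl]ethan-1-one | CC(=O)c1c(F)cc(OCOC)c(CC=C(C)C)c1OCOC | intermediate
9 | sodium (1Z)-3-[6-fluoro-2,4-bis(methoxymethoxy)-3-(3-methylbut-2-en-1-yl)phenyl]-3-oxoprop-1-en-1-olate | [Na+].[O-]/C=C\C(=O)c1c(F)cc(OCOC)c(CC=C(C)C)c1OCOC | intermediate
10 | 5,7-bis(methoxymethoxy)-6-(3-methylbut-2-en-1-yl)-4H-chromen-4-one | O=C1C=COc2cc(OCOC)c(CC=C(C)C)c(OCOC)c12 | intermediate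
11 | 4-bromophenol | Oc1ccc(Br)cc1 | starting material
12 | geranyl bromide [(2E)-1-bromo-3,7-dimethylocta-2,6-diene] | CC(C)=CCC/C(C)=C/CBr | starting material
13 | 4-bromo-2-[(2E)-3,7-dimethylocta-2,6-dien-1-yl]phenol | CC(C)=CCC/C(C)=C/Cc1cc(Br)ccc1O | intermediate
14 | 4-bromo-2-[(2E)-3,7-dimethylocta-2,6-dien-1-yl]-1-(methoxymethoxy)benzene | CC(C)=CCC/C(C)=C/Cc1cc(Br)ccc1OCOC | intermediate
15 | {3-[(2E)-3,7-dimethylocta-2,6-dien-1-yl]-4-(methoxymethoxy)phenyl}lithium | CC(C)=CCC/C(C)=C/Cc1cc([Li])ccc1OCOC | intermediate
16 | lithium {3-[(2E)-3,7-dimethylocta-2,6-dien-1-yl]-4-(methoxymethoxy)phenyl}tri(propan-2-yloxy)borate | [Li+].CC(C)=CCC/C(C)=C/Cc1cc([B-](OC(C)C)(OC(C)C)OC(C)C)ccc1OCOC | intermediate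
17 | {3-[(2E)-3,7-dimethylocta-2,6-dien-1-yl]-4-(methoxymethoxy)phenyl}boronic acid | CC(C)=CCC/C(C)=C/Cc1cc(B(O)O)ccc1OCOC | intermediate
18 | (2S)-2-{3-[(2E)-3,7-dimethylocta-2,6-dien-1-yl]-4-(methoxymethoxy)phenyl}-5,7-bis(methoxymethoxy)-6-(3-methylbut-2-en-1-yl)-2,3-dihydro-4H-chromen-4-one | CC(C)=CCC/C(C)=C/Cc1cc([C@@H]2CC(=O)c3c(cc(OCOC)c(CC=C(C)C)c3OCOC)O2)ccc1OCOC | intermediate
19 | (2S)-2-{3-[(2E)-3,7-dimethylocta-2,6-dien-1-yl]-4-hydroxyphenyl}-5,7-dihydroxy-6-(3-methylbut-2-en-1-yl)-2,3-dihydro-4H-chromen-4-one | CC(C)=CCC/C(C)=C/Cc1cc([C@@H]2CC(=O)c3c(cc(O)c(CC=C(C)C)c3O)O2)ccc1O | target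

**Totals**

Total step count: 9
Longest linear sequence: 6 steps (steps 1, 2, 3, 4, 8, 9)

**Steps most likely to fail**

Step 2. The metalation may take place next to fluorine instead of between the two acetal oxygens, and the ortho-fluoro aryllithium would then lose LiF and decompose through an aryne. The fallback fixes the site with a halogen instead of a deprotonation and sets out from 1. Iodination with I2 and NaHCO3 in water, which for resorcinols goes between the two hydroxyls, should give 5-fluoro-2-iodobenzene-1,3-diol F1. MOMCl and i-Pr2NEt then give 5-fluoro-2-iodo-1,3-bis(methoxymethoxy)benzene F2. Iodine–lithium exchange with n-BuLi at −78 °C gives aryllithium 4 regiospecifically, and prenylation as in step 2 brings the route back at 5.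

Step 4. Retro-Claisen loss of the formyl group and intermolecular displacement of fluoride by ethoxide may outrun the ring closure of the delocalised enolate onto the electron-rich, twisted fluoroarene. The fallback makes the three-carbon unit without a Claisen equilibrium and without alkoxide, and sets out from 8. Condensation with Me2NCH(OMe)2 in toluene at 110 °C gives the isolable enaminone (2E)-3-(dimethylamino)-1-[6-fluoro-2,4-bis(methoxymethoxy)-3-(3-methylbut-2-en-1-yl)phenyl]prop-2-en-1-one F3. NaOH (1.1 equiv) in DMSO/H2O at 90 °C hydrolyses it to the enolate 9, free of ethoxide and formate ester, which closes the same O1–C8a bond, and the route comes back at 10.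

Step 8. Insertion into the electron-rich, peri-substituted chromone may be slow enough for protodeboronation to win, or the facial selectivity may be insufficient (or of the opposite sense, to be checked on the first sample). The fallback separates bond formation from stereocontrol and sets out from 10 and 17. The achiral, more active catalyst [Rh(OH)(cod)]2 in dioxane/H2O at rt gives racemic 2-{3-[(2E)-3,7-dimethylocta-2,6-dien-1-yl]-4-(methoxymethoxy)phenyl}-5,7-bis(methoxymethoxy)-6-(3-methylbut-2-en-1-yl)-2,3-dihydro-4H-chromen-4-one F4. Preparative HPLC on a cellulose tris(3,5-dimethylphenylcarbamate) phase resolves it into 18 and its (2R)-enantiomer F5, which is set aside, and the route comes back at 18.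

**Further compounds**

F1 | step 2 | 5-fluoro-2-iodobenzene-1,3-diol | Oc1cc(F)cc(O)c1I
F2 | step 2 | 5-fluoro-2-iodo-1,3-bis(methoxymethoxy)benzene | COCOc1cc(F)cc(OCOC)c1I
F3 | step 4 | (2E)-3-(dimethylamino)-1-[6-fluoro-2,4-bis(methoxymethoxy)-3-(3-methylbut-2-en-1-yl)phenyl]prop-2-en-1-one | CN(C)/C=C/C(=O)c1c(F)cc(OCOC)c(CC=C(C)C)c1OCOC
F4 | step 8 | racemic 2-{3-[(2E)-3,7-dimethylocta-2,6-dien-1-yl]-4-(methoxymethoxy)phenyl}-5,7-bis(methoxymethoxy)-6-(3-methylbut-2-en-1-yl)-2,3-dihydro-4H-chromen-4-one | CC(C)=CCC/C(C)=C/Cc1cc(C2CC(=O)c3c(cc(OCOC)c(CC=C(C)C)c3OCOC)O2)ccc1OCOC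
F5 | step 8 | (2R)-2-{3-[(2E)-3,7-dimethylocta-2,6-dien-1-yl]-4-(methoxymethoxy)phenyl}-5,7-bis(methoxymethoxy)-6-(3-methylbut-2-en-1-yl)-2,3-dihydro-4H-chromen-4-one | CC(C)=CCC/C(C)=C/Cc1cc([C@H]2CC(=O)c3c(cc(OCOC)c(CC=C(C)C)c3OCOC)O2)ccc1OCOC
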